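## Structural features

The target 16 is a single carbocycle, a 1,4-benzoquinone in which five of the six ring carbons are substituted: carbonyl groups at C1 and C4, a free hydroxyl at C2, an unbranched docosyl chain at C3, a methoxy group at C5, and the only ring hydrogen at C6. The chain is joined to C3 by one C–C single bond and carries no functionality; there is no second ring and no stereocentre, so no stereochemical relationship has to be set or preserved. The C2 hydroxyl is a vinylogous acid (HO–C2=C3–C4=O) and the C5 methoxy group a vinylogous ester (MeO–C5=C6–C1=O). Both are fragile: the methoxy group can be exchanged or hydrolysed by nucleophiles, the hydroxyl is readily alkylated or acylated, and the quinone core is reducible and sensitive to base and peroxide. The real difficulty is regiochemical: four ring oxygens have to be placed around one alkyl group, and the two non-carbonyl oxygens at C2 and C5 must be told apart although they occupy almost equivalent positions. A practical difficulty is the waxy C22 chain, which governs solubility in every step. The key step exploits the fact that C3 is meta to both C1 and C5: C1, C3 and C5 define a 5-alkylcyclohexane-1,3-dione, which falls apart into an enone supplying C3–C2–C1–C6 with the chain and a malonate supplying C4 and C5. The oxygens at C4 and C2 are then introduced one at a time at positions that the substituents already present single out.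

## Logic of the disconnections

16 ⇒ 14 (through 15). No carbon–carbon bond is cut; the retrosynthetic change is reduction of the quinone and acylation of the three ring oxygens at C1, C2 and C4. The reason is stability: 16 is an acidic, chelating, nucleophile-sensitive push–pull quinone, whereas 14 is a neutral arene that can be purified and stored. The gain is that the last operation becomes a deprotection plus a two-electron oxidation on a compound that already holds every atom of 16. The demand is that the three ester C–O bonds are cleaved without touching the C5 methyl ether and that the oxidation stops at 16.

14 ⇒ 13. The C2–O bond is cut. In 13, C2 is the only ring CH that is β to the ketone-like carbonyl C4 and is not enriched by the methoxy group; the other ring CH, C6, is the donor-substituted α-carbon of the vinylogous ester. The gain is one oxygen less and a quinone with only two substituents. The demand is that an oxygen nucleophile adds at C2 and not at C6 or at the methoxy-bearing C5, in a medium that leaves the vinylogous ester intact.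

13 ⇒ 12. The C4–O bond is cut. C4 is para to the hydroxyl-bearing C1 of 12, the position at which one-electron oxidants deliver oxygen to a phenol. The gain is a plain 1,3,5-trisubstituted benzene with two oxygens. The demand is para rather than ortho oxygenation although C4 lies between the chain and the methoxy group, and an oxidant that can reach a waxy substrate.

12 ⇒ 10 (through 11). The C5–OMe bond is cut and two hydrogens are returned to the ring, so that the arene becomes a saturated 1,3-dione. The reason is symmetry: in 10 the two oxygens are related by a mirror plane through C3 and C6, so a single enol etherification differentiates them with no selectivity problem. The gain is a ring that is the direct product of carbonyl condensation chemistry. The demand is exactly one etherification and one dehydrogenation, without substitution of the electron-rich product.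

10 ⇒ 5 + 6 (through 7, 8 and 9). Two ring bonds are cut, C3–C4 and C5–C6, and a carboxyl group is restored at C4. C1 and C5 stand in a 1,5-relationship through C2–C3–C4 (conjugate-addition retron) and in a 1,3-relationship through C6 (acylation retron), so both cuts follow natural polarity. The gain is the largest of the route: the carbocycle is dissolved into a linear enone and a three-carbon diester. The demand is that the stabilised carbanion adds 1,4, that the methyl terminus C6 is then acylated intramolecularly, and that the surplus carboxyl is removed without opening the β-diketone.

5 ⇒ 1 + 2 (through 3 and 4). The bond between C3 and the first chain carbon is cut. This divides 5 into a C22 nucleophile and a C4 electrophile, both articles of commerce, and sets the chain length by the choice of halide. The demand is that the organometallic attacks the β-carbon once only and that the leaving group departs to restore the C2=C3 double bond.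

## Other disconnections considered

Alternative 1: The cut is the C4–C5 ring bond, in the sense of a Moore ring expansion.
- Precursor: 3-tert-butoxy-2-docosyl-4-hydroxy-4-(methoxyethynyl)cyclobut-2-en-1-one A2. It would come from di-tert-butyl squarate A3 by addition of 3 and acid-induced transposition to 3-tert-butoxy-4-docosylcyclobut-3-ene-1,2-dione A4, followed by addition of lithiated methoxyethyne A5 to the ketone-like carbonyl next to the tert-butoxy carbon.
- Forward key step: heating A2 should open the four-membered ring (4π electrocyclic opening, hydroxyl turning outward) to an enynyl ketene. Bonding of the ketene carbon to the methoxy-bearing alkyne terminus and hydrogen transfer in the resulting diradical would give 2-tert-butoxy-3-docosyl-5-methoxy-1,4-benzoquinone A1. Acidolysis of the tert-butyl ether would then give 16.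
- In its favour: every substituent is placed by construction, the two non-carbonyl oxygens are differentiated from the start as tert-butyl and methyl ethers, and no late oxidation is needed. The sequence is convergent and about five operations long. On programming of the substitution pattern and on step count it is the better plan.
- Against it here: A5 is a low-boiling, unstable alkyne that must be generated and used at once, and A3 and A4 are acid- and heat-labile. The key step also carries a ring-size risk: a radical-stabilising substituent on the alkyne terminus, which an alkoxy group is, is expected to favour closure to a five-membered alkylidenecyclopentenedione over the quinone.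
- Comparison: the alternative is a thermal pericyclic and diradical cascade whose outcome hinges on a substituent effect. The chosen annulation is an anionic cascade under thermodynamic control in which only one ring size can form. The chosen plan pays for this with three oxidation-level steps after ring formation, each with a single accessible site and stable, inexpensive reagents.

Alternative 2: Three ring bonds are cut, C1–C6, C4–C5 and C1–C2 (Danheiser benzannulation), leading back to 3-docosylcyclobut-2-en-1-one A6 and A5.
- Forward key step: heating A6 should generate a vinylketene that undergoes [2+2] cycloaddition with A5. 4π opening of the resulting vinylcyclobutenone, 6π electrocyclisation of the dienylketene and tautomerisation would give 3-docosyl-5-methoxyphenol A7, the same compound as 12.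
- In its favour: the polarity of ketene and ynol ether fixes the regiochemistry, so the methoxy group arrives meta to the hydroxyl with the two oxygens already differentiated. The arene forms directly at the phenol oxidation level with no separate dehydrogenation. In regiochemical security it is the equal of the chosen key step, and from A6 it reaches the phenol in one operation where the chosen plan needs steps 2 and 3.
- Against it here: A6 is not an article of commerce and needs its own two- or three-step preparation (for instance from a 3-alkoxycyclobutenone and 3). A5 is again required and tends to polymerise at the temperature of the cascade. Everything after A7 is identical with steps 4 to 6, so the alternative changes only the way to 12.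
- Comparison: counting the preparation of A6 and A5, the step economy is equal at best. The four-stage pericyclic cascade is elegant but gives no advantage in the oxidation endgame, whereas the chosen plan reaches 12 from a commodity diester and a one-step enone with ordinary alkoxide base.

Alternative 3: The ring bonds C3–C4 and C6–C1 are cut, dividing the ring into ethyl 2-oxopentacosanoate A8 (C1–C2–C3 with the chain) and ethyl pyruvate A9 (C4–C5–C6).
- Forward key step: an alkoxide base would effect two Claisen acylations, the C3 methylene of A8 on the ester of A9 and the methyl group of A9 on the ester of A8. This would give 3-docosyl-2,5-dihydroxy-1,4-benzoquinone A10 directly at the dihydroxyquinone oxidation level. Selective O-methylation of the less hindered C5 hydroxyl by acid-catalysed methanolysis would then complete 16.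
- In its favour: it is the shortest plan on paper. All four oxygens are in place after one operation and no redox step is needed, so in oxidation-state and step economy it is clearly better than the chosen plan. The type of bond formation, two carbonyl condensations that close the ring, is the same.
- Against it here: the crossed condensation has no built-in selectivity. Both partners are at once enolisable nucleophiles and doubly electrophilic, A9 self-condenses readily, and homo-dimeric dihydroxyquinones are expected alongside A10, so the key step is statistical at best. A8 needs a C23 chain plus two carbons and cannot be made from 1 without homologation. The final methylation must distinguish two vinylogous acids that differ only in the neighbouring chain.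
- Comparison: the chosen annulation assigns the roles unambiguously (6 is only a nucleophile until the Michael addition is over, 5 only an electrophile) and differentiates the two oxygens through the single enol ether of a symmetric dione, at the cost of three additional oxidation steps.

Key step: step 2

Remark on the chemistry: the second bond of the key step is strictly a Claisen acylation of a ketone enolate by an ester (a Dieckmann-type closure), and intermediates 4, 7, 8, 9 and 11 are racemic, which is of no consequence because every stereocentre is erased on the way to 12.

## Route

Step 1
Reactants: 1 1-bromodocosane; 2 (E)-4-(dimethylamino)but-3-en-2-one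
Product: 5 (E)-hexacos-3-en-2-one, via docosylmagnesium bromide 3 (not isolated), via 4-(dimethylamino)hexacosan-2-one 4 (not isolated)
Conditions: Mg, THF, 45 °C; then 2, THF, 0 °C to rt; then 1 M HCl, rt to 40 °C
Reagents that add atoms: none
Why: Benary reaction: the organomagnesium reagent 3 adds to the iminium-like β-carbon of the vinylogous amide 2 (conjugate addition), and the magnesium enolate of 4 keeps its amino group until the acidic work-up, so a second alkyl transfer cannot take place. Protonation and E1cB loss of dimethylamine then give the conjugated enone as the thermodynamically favoured E isomer.

Step 2
Reactants: 5 (E)-hexacos-3-en-2-one; 6 dimethyl malonate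
Product: 10 5-docosylcyclohexane-1,3-dione, via dimethyl 2-(2-oxohexacosan-4-yl)malonate 7 (not isolated), via methyl 2-docosyl-4,6-dioxocyclohexane-1-carboxylate 8 (not isolated), via 2-docosyl-4,6-dioxocyclohexane-1-carboxylic acid 9 (not isolated)
Conditions: NaOMe (1.2 equiv), MeOH–THF, reflux; then 2 M NaOH aq., reflux; then conc. HCl to pH 1, 80 °C
Reagents that add atoms: none
Why: Methoxide deprotonates 6, and the soft, stabilised malonate anion adds to the β-carbon of 5 (the future C3) to give the Michael adduct 7, forming C3–C4. Proton transfer under the equilibrating conditions produces the methyl ketone enolate (future C6), which attacks one malonate ester carbonyl (future C5) and expels methoxide, forming C5–C6 and the ring. This closure is a 6-(enolendo)-exo-trig Claisen acylation and the only one open to 7, because the internal enolate could close only a four-membered ring. The sequence is pulled forward, including the reversible Michael step, by irreversible deprotonation of the β-diketone 8 to its delocalised enolate. Aqueous NaOH then saponifies the remaining ester, and acidification with heating decarboxylates the β-keto acid 9 through the usual cyclic transition state to give 10. The closest known reaction type is the classical Michael–Claisen annulation of malonates with alk-3-en-2-ones to 5-alkylcyclohexane-1,3-diones. No stereocentre survives: the centres created at C3 and C4 in 7 to 9 are racemic, that at C4 is removed with the carboxyl group, and C3 ends on a mirror plane. The selectivities needed are 1,4- over 1,2-addition and C- over O-acylation, secured by the soft nucleophile, thermodynamic control in methanol and the geometry of the tether.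

Step 3
Reactants: 10 5-docosylcyclohexane-1,3-dione
Product: 12 3-docosyl-5-methoxyphenol, via 5-docosyl-3-methoxycyclohex-2-en-1-one 11 (not isolated)
Conditions: I2 (2 equiv), MeOH–(CH2Cl)2, reflux
Reagents that add atoms: methanol, CO
Why: Iodine–methanol aromatisation of a cyclohexane-1,3-dione: HI formed in situ catalyses conversion of the mirror-symmetric dione into its single mono enol ether 11, which is iodinated next to the carbonyl and loses HI to a cross-conjugated dienone that tautomerises to the phenol. Because the two oxygens of 10 are equivalent, one etherification differentiates OH and OMe without a statistical methylation, and the stereocentre of 11 is erased.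

Step 4
Reactants: 12 3-docosyl-5-methoxyphenol
Product: 13 2-docosyl-6-methoxy-1,4-benzoquinone
Conditions: K2[ON(SO3)2] (Fremy's salt, 2.5 equiv), KH2PO4 aq., Bu4NCl (cat.), CH2Cl2–H2O, rt
Reagents that add atoms: Fremy's salt (dipotassium nitrosodisulfonate), [K+].[K+].[O]N(S(=O)(=O)[O-])S(=O)(=O)[O-]
Why: Teuber oxidation: the nitroxyl radical abstracts the phenolic hydrogen, a second equivalent couples at the free para carbon C4, and loss of imidodisulfonate gives the para-quinone. Para attack is preferred over ortho attack when the para position is unsubstituted, as is established for 3-alkyl-5-methoxyphenols; the phase-transfer salt carries the oxidant to the lipophilic phenol.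

Step 5
Reactants: 13 2-docosyl-6-methoxy-1,4-benzoquinone
Product: 14 3-docosyl-5-methoxybenzene-1,2,4-triyl triacetate
Conditions: Ac2O, H2SO4 (cat.), rt to 40 °C
Reagents that add atoms: acetic anhydride, CC(=O)OC(C)=O
Why: Thiele–Winter acetoxylation: the acid-activated quinone takes up acetate by conjugate addition at C2, the only ring CH that is β to the ketone-like carbonyl C4 and para to the methoxy group, whereas C6 is the electron-rich α-carbon of the vinylogous ester and is not attacked. Enolisation and exhaustive acetylation trap the hydroxyhydroquinone as the stable triacetate.

Step 6
Reactants: 14 3-docosyl-5-methoxybenzene-1,2,4-triyl triacetate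
Product: 16 3-docosyl-2-hydroxy-5-methoxy-1,4-benzoquinone (3-docosyl-2-hydroxy-5-methoxycyclohexa-2,5-diene-1,4-dione), via 3-docosyl-5-methoxybenzene-1,2,4-triol 15 (not isolated)
Conditions: NaOMe (3.3 equiv), MeOH–THF, argon, 0 °C to rt; then FeCl3, aq. HCl, 0 °C
Reagents that add atoms: none
Why: Methoxide-mediated transesterification (Zemplén-type deacetylation) frees the three phenols and leaves the aryl methyl ether untouched, and FeCl3 then oxidises the electron-rich triol 15 by two electrons to the hydroxy-para-quinone, the stable tautomer. Working under argon with a metal oxidant avoids forming H2O2 beside the hydroxyquinone anion, and the C5 methoxy group, now a vinylogous ester, meets only cold dilute acid for a short time.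

## Compound list

1 | 1-bromodocosane | CCCCCCCCCCCCCCCCCCCCCCBr | starting material
2 | (E)-4-(dimethylamino)but-3-en-2-one | CN(C)/C=C/C(C)=O | starting material
3 | docosylmagnesium bromide | CCCCCCCCCCCCCCCCCCCCCC[Mg]Br | intermediate (not isolated)
4 | 4-(dimethylamino)hexacosan-2-one (racemic) | CCCCCCCCCCCCCCCCCCCCCCC(CC(C)=O)N(C)C | intermediate (not isolated)
5 | (E)-hexacos-3-en-2-one | CCCCCCCCCCCCCCCCCCCCCC/C=C/C(C)=O | intermediate
6 | dimethyl malonate | COC(=O)CC(=O)OC | starting material
7 | dimethyl 2-(2-oxohexacosan-4-yl)malonate (racemic) | CCCCCCCCCCCCCCCCCCCCCCC(CC(C)=O)C(C(=O)OC)C(=O)OC | intermediate (not isolated)
8 | methyl 2-docosyl-4,6-dioxocyclohexane-1-carboxylate (racemic, present as its sodium enolate) | CCCCCCCCCCCCCCCCCCCCCCC1CC(=O)CC(=O)C1C(=O)OC | intermediate (not isolated)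
9 | 2-docosyl-4,6-dioxocyclohexane-1-carboxylic acid (racemic) | CCCCCCCCCCCCCCCCCCCCCCC1CC(=O)CC(=O)C1C(=O)O | intermediate (not isolated)
10 | 5-docosylcyclohexane-1,3-dione (achiral) | CCCCCCCCCCCCCCCCCCCCCCC1CC(=O)CC(=O)C1 | intermediate
11 | 5-docosyl-3-methoxycyclohex-2-en-1-one (racemic) | CCCCCCCCCCCCCCCCCCCCCCC1CC(OC)=CC(=O)C1 | intermediate (not isolated)
12 | 3-docosyl-5-methoxyphenol | CCCCCCCCCCCCCCCCCCCCCCc1cc(O)cc(OC)c1 | intermediate
13 | 2-docosyl-6-methoxy-1,4-benzoquinone | CCCCCCCCCCCCCCCCCCCCCCC1=CC(=O)C=C(OC)C1=O | intermediate
14 | 3-docosyl-5-methoxybenzene-1,2,4-triyl triacetate | CCCCCCCCCCCCCCCCCCCCCCc1c(OC(C)=O)c(OC(C)=O)cc(OC)c1OC(C)=O | intermediate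
15 | 3-docosyl-5-methoxybenzene-1,2,4-triol | CCCCCCCCCCCCCCCCCCCCCCc1c(O)c(O)cc(OC)c1O | intermediate (not isolated)
16 | 3-docosyl-2-hydroxy-5-methoxy-1,4-benzoquinone | CCCCCCCCCCCCCCCCCCCCCCC1=C(O)C(=O)C=C(OC)C1=O | target

## Step count and least certain steps

Total step count: 6. Longest linear sequence: 6 steps (1 → 5 → 10 → 12 → 13 → 14 → 16).

Step 2 (key step). The most likely failure is stalling at the open-chain Michael adduct or reversal to 5 and 6, because the waxy enone and the sodium enolate of the cyclised product are poorly soluble in methanol and aldol self-condensation of the methyl ketone competes. Ring fission of the β-diketone by hydroxide (retro-Claisen) during saponification is the second concern. The fallback gives up the annulation and attaches the chain to a preformed arene. It sets out from 3 (made from 1 as in step 1), which is coupled with 1-bromo-3,5-dimethoxybenzene under NiCl2(dppp) catalysis (Kumada coupling, THF, reflux) to give 1-docosyl-3,5-dimethoxybenzene F2. One of the two equivalent methyl ethers is then cleaved with NaSEt in DMF at 140 °C (SN2 at methyl; the phenoxide formed shields the second ether), and the route is rejoined at 12.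

Step 1. The most likely failure is competing 1,2-addition to the carbonyl or deprotonation of the acetyl group by the basic organomagnesium reagent, together with Wurtz homocoupling during formation of the long-chain reagent. The fallback sets out from 3: formylation with DMF (Bouveault aldehyde synthesis; THF, 0 °C, then aq. HCl) should give tricosanal F1. Wittig olefination of F1 with the stabilised ylide Ph3P=CHC(O)CH3 (toluene, 90 °C) then gives the E-enone, and the route is rejoined at 5.

Step 3. The most likely failure is over-etherification, a second enol ether forming before dehydrogenation and leading to the dimethyl ether, and nuclear iodination of the very electron-rich phenol once it has formed. The fallback sets out from 10 and separates the two events. Acid-catalysed etherification (TsOH, MeOH, reflux) gives 11, which is now isolated. Kinetic deprotonation at C6 with LDA (THF, −78 °C) and trapping with PhSeCl gives 5-docosyl-3-methoxy-6-(phenylselanyl)cyclohex-2-en-1-one F3. Oxidation with H2O2 (CH2Cl2, pyridine, 0 °C to rt) and syn-elimination of the selenoxide give a cross-conjugated dienone that tautomerises, and the route is rejoined at 12.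

Step 4. The most likely failure is slow transfer of the oxidant to the lipophilic phenol, leaving the oxidation incomplete, and attack at an ortho carbon because the para carbon lies between two substituents. The fallback sets out from 12 and replaces the radical oxidation by a two-electron one. Two equivalents of the trivalent iodine reagent PhI(OAc)2 in MeOH at 0 °C, through two successive oxidations with capture of methanol at C4, should give the quinone monoketal 3-docosyl-4,4,5-trimethoxycyclohexa-2,5-dien-1-one F4. Dilute aqueous HCl in THF at rt hydrolyses the ketal, and the route is rejoined at 13.

Step 5. The most likely failure is sluggish conjugate acetoxylation, since C2 is shielded by the neighbouring chain in a 2,6-disubstituted quinone, and acid-mediated cleavage of the vinylogous methyl ester, which would erase the distinction between the two oxygens. The fallback sets out from 13 and brings in the C2 oxygen as an epoxide. Nucleophilic epoxidation (H2O2, Na2CO3, THF–MeOH–H2O, 0 °C) of the chain-bearing double bond, the only one not deactivated by the methoxy donor, should give 1-docosyl-3-methoxy-7-oxabicyclo[4.1.0]hept-3-ene-2,5-dione F5 (racemic, cis-fused). Brief treatment with H2SO4 in AcOH at 0 °C to rt isomerises the epoxide by opening at the chain-bearing carbon and loss of the C2 proton. The route is rejoined at 16, with steps 5 and 6 bypassed.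

## Further compounds

F1 | step 1 | tricosanal | CCCCCCCCCCCCCCCCCCCCCCC=O
F2 | step 2 | 1-docosyl-3,5-dimethoxybenzene | CCCCCCCCCCCCCCCCCCCCCCc1cc(OC)cc(OC)c1
F3 | step 3 | 5-docosyl-3-methoxy-6-(phenylselanyl)cyclohex-2-en-1-one (racemic) | CCCCCCCCCCCCCCCCCCCCCCC1CC(OC)=CC(=O)C1[Se]c1ccccc1
F4 | step 4 | 3-docosyl-4,4,5-trimethoxycyclohexa-2,5-dien-1-one | CCCCCCCCCCCCCCCCCCCCCCC1=CC(=O)C=C(OC)C1(OC)OC
F5 | step 5 | 1-docosyl-3-methoxy-7-oxabicyclo[4.1.0]hept-3-ene-2,5-dione (racemic) | CCCCCCCCCCCCCCCCCCCCCCC12OC1C(=O)C=C(OC)C2=O
A1 | alternative 1 | 2-tert-butoxy-3-docosyl-5-methoxy-1,4-benzoquinone | CCCCCCCCCCCCCCCCCCCCCCC1=C(OC(C)(C)C)C(=O)C=C(OC)C1=O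
A2 | alternative 1 | 3-tert-butoxy-2-docosyl-4-hydroxy-4-(methoxyethynyl)cyclobut-2-en-1-one (racemic) | CCCCCCCCCCCCCCCCCCCCCCC1=C(OC(C)(C)C)C(O)(C#COC)C1=O
A3 | alternative 1 | di-tert-butyl squarate (3,4-di-tert-butoxycyclobut-3-ene-1,2-dione) | CC(C)(C)OC1=C(OC(C)(C)C)C(=O)C1=O
A4 | alternative 1 | 3-tert-butoxy-4-docosylcyclobut-3-ene-1,2-dione | CCCCCCCCCCCCCCCCCCCCCCC1=C(OC(C)(C)C)C(=O)C1=O
A5 | alternative 1 | methoxyethyne | COC#C
A6 | alternative 2 | 3-docosylcyclobut-2-en-1-one | CCCCCCCCCCCCCCCCCCCCCCC1=CC(=O)C1
A7 | alternative 2 | 3-docosyl-5-methoxyphenol | CCCCCCCCCCCCCCCCCCCCCCc1cc(O)cc(OC)c1
A8 | alternative 3 | ethyl 2-oxopentacosanoate | CCCCCCCCCCCCCCCCCCCCCCCC(=O)C(=O)OCC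
A9 | alternative 3 | ethyl pyruvate | CC(=O)C(=O)OCC
A10 | alternative 3 | 3-docosyl-2,5-dihydroxy-1,4-benzoquinone | CCCCCCCCCCCCCCCCCCCCCCC1=C(O)C(=O)C=C(O)C1=O
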